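**Retrosynthetic overview**

1. The bridged dihydropyran (enol ether) is closed last: the C14 aldehyde oxygen opens a 4α,15-epoxide at C4, then H10 is lost.
2. The 8β-ester/9α-acetate pair comes from α-epoxidation of a C8=C9 alkene and carboxylate opening at C8; the exo-methylene comes from Mannich methylenation of the trans 6α,12-lactone.
3. The C8=C9 alkene, the lactone oxygen O6 and the lactone ring all arise from one E1cB opening/deconjugation/lactonisation of a 6α,9α-oxygen-bridged tricycle.
4. Key step: a dearomatising formal (4+3) cycloaddition (rhodium-carbenoid cyclopropanation/Cope) of methyl furan-3-ylacetate with a cyclopentenyl diazoacetate builds the seven-membered ring and sets C5, C6 and C9.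
5. Ring order: cyclopentane (from 3-ethoxycyclopentenone) → seven-membered carbocycle with oxygen bridge → γ-lactone → dihydropyran.

Assumption: guaianolide numbering is used in all names (ring carbons C1–C10, lactone carbons C11–C13, C14 on C10, C15 on C4); α is the face of H1 and H5 in the target.
Assumption: Rh2(R-DOSP)4, dirhodium tetrakis[(R)-N-(4-dodecylphenylsulfonyl)prolinate], is taken to give the cycloadduct enantiomer drawn; if it gives the mirror image, Rh2(S-DOSP)4 is used instead.
Assumption: the C10 configuration drawn for the intermediates between ring-opening and the final step (H10α) and the undefined C11 of the Mannich intermediates do not matter, because both carbons become sp2.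

**Step 1**
Reactants: 1 3-ethoxycyclopent-2-en-1-one; 2 benzyl acetate
Product: 4 benzyl 2-(3-oxocyclopent-1-en-1-yl)acetate, via ethoxy hydroxy ester adduct 3 (not isolated)
Conditions: LiN(iPr)2, THF, −78 °C, then 1; then 1 M HCl, rt
Reagents that add atoms: water, O
Why: Stork–Danheiser transposition: 1,2-addition of the ester lithium enolate to the vinylogous ester, then acid hydrolysis and dehydration, gives the 3-substituted enone; no stereocentre is formed.

**Step 2**
Reactants: 4 benzyl 2-(3-oxocyclopent-1-en-1-yl)acetate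
Product: 5 benzyl 2-(1,4-dioxaspiro[4.4]non-6-en-7-yl)acetate
Conditions: (TMSOCH2)2, TMSOTf (cat.), CH2Cl2, −78 °C
Reagents that add atoms: 1,2-bis(trimethylsilyloxy)ethane, C[Si](C)(C)OCCO[Si](C)(C)C
Why: Noyori ketalisation at low temperature protects the enone carbonyl (future C4) as the dioxolane without moving the ring double bond, which must stay at the future C1=C5 position.

**Step 3**
Reactants: 5 benzyl 2-(1,4-dioxaspiro[4.4]non-6-en-7-yl)acetate
Product: 6 benzyl 2-diazo-2-(1,4-dioxaspiro[4.4]non-6-en-7-yl)acetate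
Conditions: p-ABSA, DBU, MeCN, 0 °C
Reagents that add atoms: 4-acetamidobenzenesulfonyl azide, CC(=O)Nc1ccc(cc1)S(=O)(=O)N=[N+]=[N-]
Why: Regitz diazo transfer to the ester α-methylene, which is activated by the ester and the adjacent alkene, gives the vinyldiazoacetate.

**Step 4**
Reactants: 6 benzyl 2-diazo-2-(1,4-dioxaspiro[4.4]non-6-en-7-yl)acetate; 7 methyl 2-(furan-3-yl)acetate
Product: 9 oxygen-bridged tricyclic diene diester (6α,9α-epoxy cycloadduct), via cis-divinylcyclopropane 8 (not isolated)
Conditions: Rh2(R-DOSP)4 (1 mol %), 7 (3 equiv), hexanes–PhCF3, −40 °C to rt, slow addition of 6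
Reagents that add atoms: none
Why: Davies tandem cyclopropanation/Cope rearrangement (formal (4+3) cycloaddition): the rhodium vinylcarbenoid cyclopropanates the less hindered C4=C5 bond of the furan (breaking its aromaticity), the cis-divinylcyclopropane rearranges through a boat transition state that places H5 syn to the new oxygen bridge, and the chiral dirhodium carboxylate sets the absolute configuration of C6, C9 and C5.

**Step 5**
Reactants: 9 oxygen-bridged tricyclic diene diester
Product: 10 saturated oxygen-bridged C14 acid methyl ester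
Conditions: H2 (60 bar), Pd/C, EtOAc, 40 °C
Reagents that add atoms: none
Why: Heterogeneous hydrogenation adds hydrogen to both alkenes from the exo face (syn to the oxygen bridge), setting H7α, H1α and H10α, and hydrogenolysis of the benzyl ester frees the C14 acid.

**Step 6**
Reactants: 10 saturated oxygen-bridged C14 acid methyl ester
Product: 13 β,γ-unsaturated C14 acid trans-6α,12-lactone, via ring-opened conjugated enoic acid 11 (not isolated), via deconjugated hydroxy ester acid 12 (not isolated)
Conditions: LiN(iPr)2 (4.5 equiv), THF–DMPU, −78 to 0 °C; AcOH, −78 °C; then PPTS (cat.), PhMe, 50 °C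
Reagents that add atoms: none
Why: E1cB opening of the β-alkoxy acid (the C10 enediolate expels the C9–O bond and leaves the C6 oxygen with its α configuration), γ-deprotonation to the dienediolate and kinetic α-protonation (deconjugation to the C8=C9 acid, H10 from the convex α face), then acid-catalysed lactonisation to the trans 6α,12-lactone.

**Step 7**
Reactants: 13 β,γ-unsaturated C14 acid trans-6α,12-lactone
Product: 15 C14 primary alcohol, via isobutyl carbonic mixed anhydride 14 (not isolated)
Conditions: iBuOCOCl, N-methylmorpholine, THF, −15 °C; then NaBH4, THF–H2O, 0 °C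
Reagents that add atoms: none
Why: Activation as the mixed carbonic anhydride makes the acid carbonyl the most electrophilic site, so NaBH4 reduces it to the primary alcohol and leaves the γ-lactone intact (chemoselective acid reduction).

**Step 8**
Reactants: 15 C14 primary alcohol
Product: 16 C14 tert-butyldimethylsilyl ether
Conditions: TBSCl, imidazole, CH2Cl2, rt
Reagents that add atoms: tert-butyldimethylsilyl chloride, CC(C)(C)[Si](C)(C)Cl
Why: Standard silylation of the only hydroxyl group protects C14–OH for the base, oxidation and acylation steps that follow.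

**Step 9**
Reactants: 16 C14 tert-butyldimethylsilyl ether
Product: 19 α-methylene lactone, via Mannich base 17 (not isolated), via trimethylammonium iodide 18 (not isolated)
Conditions: LiN(iPr)2, THF, −78 °C; CH2=NMe2 I, −78 to 0 °C; then MeI, MeOH; then NaHCO3, CH2Cl2–H2O, rt
Reagents that add atoms: dimethylmethyleneammonium iodide (Eschenmoser's salt), C=[N+](C)C.[I-]
Why: Eschenmoser methylenation: the lactone lithium enolate (the only enolisable carbonyl) undergoes a Mannich reaction, and quaternisation with Hofmann-type elimination gives the C11=C13 exo-methylene.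

**Step 10**
Reactants: 19 α-methylene lactone
Product: 20 8α,9α-epoxide
Conditions: mCPBA, CH2Cl2, 0 °C
Reagents that add atoms: 3-chloroperoxybenzoic acid, OOC(=O)c1cccc(Cl)c1
Why: Prilezhaev epoxidation selects the electron-rich cis C8=C9 alkene over the conjugated exo-methylene and occurs on the α face, away from the β-oriented C10 silyloxymethyl group and the C7–C11 bond, which sets the 9α oxygen.

**Step 11**
Reactants: 20 8α,9α-epoxide; 21 (R)-2-methylbutanoic acid
Product: 23 8β-[(R)-2-methylbutanoate] 9α-acetate, via 9-hydroxy 8-ester 22 (not isolated)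
Conditions: 21 (5 equiv), Cs2CO3 (0.2 equiv), DMF, 80 °C; then Ac2O, DMAP, pyridine, 0 °C
Reagents that add atoms: acetic anhydride, CC(=O)OC(C)=O
Why: Carboxylate SN2 opening of the epoxide at C8, the oxirane carbon remote from the bulky C10 CH2OTBS group, with inversion gives the 8β-acyloxy-9α-ol (trans, as in the target), and acetylation in the same flask traps it before acyl migration.

**Step 12**
Reactants: 23 8β-[(R)-2-methylbutanoate] 9α-acetate
Product: 24 C4 ketone
Conditions: PPTS, acetone–H2O (10:1), 50 °C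
Reagents that add atoms: water, O
Why: Mild acid-catalysed hydrolysis of the dioxolane frees the C4 ketone while the silyl ether, esters and lactone survive pyridinium tosylate.

**Step 13**
Reactants: 24 C4 ketone
Product: 25 4(15)-exocyclic alkene
Conditions: Zn, CH2Br2, TiCl4, THF–CH2Cl2, 0 °C to rt
Reagents that add atoms: dibromomethane, BrCBr
Why: Lombardo–Takai methylenation with the non-basic CH2Br2/Zn/TiCl4 reagent converts the ketone chemoselectively (esters and lactone are inert) and does not epimerise the adjacent C5 centre.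

**Step 14**
Reactants: 25 4(15)-exocyclic alkene
Product: 26 C14 alcohol
Conditions: HF·pyridine, pyridine, THF, 0 °C
Reagents that add atoms: none
Why: Buffered fluoride desilylation frees the C14 alcohol without ester cleavage or acyl migration.

**Step 15**
Reactants: 26 C14 alcohol
Product: 27 C14 aldehyde
Conditions: Dess–Martin periodinane, pyridine, CH2Cl2, 0 °C
Reagents that add atoms: none
Why: Dess–Martin oxidation under buffered, non-basic conditions gives the β-acetoxy aldehyde without elimination of acetic acid.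

**Step 16**
Reactants: 27 C14 aldehyde
Product: 29 target CNP0013863.3, via 4α,15-epoxy aldehyde 28 (not isolated)
Conditions: DMDO, acetone–CH2Cl2, −30 °C; then PPTS (10 mol %), CH2Cl2, −30 to 0 °C
Reagents that add atoms: dimethyldioxirane, CC1(C)OO1
Why: Proposed new method: DMDO epoxidises the exocyclic C4=C15 alkene from the convex α face (anti to the C5–C6 bond), then mild acid lets the aldehyde oxygen open the oxirane at the tertiary C4 with inversion through a six-membered transition state (setting the 4β oxygen and releasing the C15 alcohol), and the oxocarbenium ion loses H10 to give the enol ether; the closest known chemistry is acid-catalysed epoxide opening by a neighbouring carbonyl oxygen (bicyclic acetal formation from keto epoxides).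

**Compound list**

1 | 3-ethoxycyclopent-2-en-1-one | CCOC1=CC(=O)CC1 | starting material
2 | benzyl acetate | CC(=O)OCc1ccccc1 | starting material
3 | benzyl 2-(3-ethoxy-1-hydroxycyclopent-2-en-1-yl)acetate (racemic 1,2-adduct) | CCOC1=CC(O)(CC(=O)OCc2ccccc2)CC1 | intermediate
4 | benzyl 2-(3-oxocyclopent-1-en-1-yl)acetate | O=C1CCC(CC(=O)OCc2ccccc2)=C1 | intermediate
5 | benzyl 2-(1,4-dioxaspiro[4.4]non-6-en-7-yl)acetate | O=C(CC1=CC2(CC1)OCCO2)OCc1ccccc1 | intermediate
6 | benzyl 2-diazo-2-(1,4-dioxaspiro[4.4]non-6-en-7-yl)acetate | [N-]=[N+]=C(C(=O)OCc1ccccc1)C1=CC2(CC1)OCCO2 | intermediate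
7 | methyl 2-(furan-3-yl)acetate | COC(=O)Cc1ccoc1 | starting material
8 | cis-divinylcyclopropane: 2-oxabicyclo[3.1.0]hex-3-ene from the furan, cyclopropane carbon bearing exo CO2Bn and endo ketal-cyclopentenyl, CH2CO2Me on the enol ether carbon | COC(=O)CC1=CO[C@@H]2[C@H]1[C@]2(C(=O)OCc3ccccc3)C4=CC5(CC4)OCCO5 | intermediate
9 | cycloadduct: 6α,9α-oxygen bridge, C1=C10 and C7=C8 double bonds, 5αH, C10–CO2Bn (C14), C7–CH2CO2Me (C11, C12), C4 ethylene ketal | O=C(OCc1ccccc1)C2=C3CCC4(OCCO4)[C@@H]3[C@H]5O[C@@H]2C=C5CC(=O)OC | intermediate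
10 | saturated bridged acid: 6α,9α-oxygen bridge, 1αH, 5αH, 7αH, 10αH, C14 carboxylic acid, C7β–CH2CO2Me, C4 ketal | OC(=O)[C@@H]2[C@@H]3CCC4(OCCO4)[C@@H]3[C@H]5O[C@@H]2C[C@H]5CC(=O)OC | intermediate
11 | ring-opened 9(10)-en-14-oic acid: 6α-OH, C7β–CH2CO2Me, 1αH, 5αH, C4 ketal | OC(=O)C2=CC[C@@H](CC(=O)OC)[C@H](O)[C@H]3C4(OCCO4)CC[C@@H]23 | intermediate
12 | 8(9)-en-14-oic acid (10αH): 6α-OH, C7β–CH2CO2Me, C4 ketal | OC(=O)[C@H]2C=C[C@@H](CC(=O)OC)[C@H](O)[C@H]3C4(OCCO4)CC[C@@H]23 | intermediate
13 | 8(9)-ene trans-6α,12-lactone (7αH) with C14 carboxylic acid (10αH), C4 ketal | OC(=O)[C@H]2C=C[C@H]5CC(=O)O[C@@H]5[C@H]3C4(OCCO4)CC[C@@H]23 | intermediate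
14 | isobutyl carbonic mixed anhydride of 13 | CC(C)COC(=O)OC(=O)[C@H]2C=C[C@H]5CC(=O)O[C@@H]5[C@H]3C4(OCCO4)CC[C@@H]23 | intermediate
15 | 14-hydroxy 8(9)-ene 6α,12-lactone, C4 ketal | OC[C@H]2C=C[C@H]5CC(=O)O[C@@H]5[C@H]3C4(OCCO4)CC[C@@H]23 | intermediate
16 | 14-O-TBS ether of 15 | CC(C)(C)[Si](C)(C)OC[C@H]2C=C[C@H]5CC(=O)O[C@@H]5[C@H]3C4(OCCO4)CC[C@@H]23 | intermediate
17 | 11-(dimethylaminomethyl) lactone (C11 epimers, undefined) | CC(C)(C)[Si](C)(C)OC[C@H]2C=C[C@H]5C(CN(C)C)C(=O)O[C@@H]5[C@H]3C4(OCCO4)CC[C@@H]23 | intermediate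
18 | trimethylammonium iodide of 17 | CC(C)(C)[Si](C)(C)OC[C@H]2C=C[C@H]5C(C[N+](C)(C)C)C(=O)O[C@@H]5[C@H]3C4(OCCO4)CC[C@@H]23.[I-] | intermediate
19 | 11(13)-methylene 6α,12-lactone, 8(9)-ene, 14-OTBS, C4 ketal | CC(C)(C)[Si](C)(C)OC[C@H]2C=C[C@H]5C(=C)C(=O)O[C@@H]5[C@H]3C4(OCCO4)CC[C@@H]23 | intermediate
20 | 8α,9α-epoxide of 19 | CC(C)(C)[Si](C)(C)OC[C@H]2[C@@H]6O[C@@H]6[C@H]5C(=C)C(=O)O[C@@H]5[C@H]3C4(OCCO4)CC[C@@H]23 | intermediate
21 | (R)-2-methylbutanoic acid | CC[C@@H](C)C(O)=O | starting material
22 | 8β-[(R)-2-methylbutanoyloxy]-9α-hydroxy compound (14-OTBS, C4 ketal, methylene lactone) | CC(C)(C)[Si](C)(C)OC[C@H]2[C@H](O)[C@@H](OC(=O)[C@H](C)CC)[C@H]5C(=C)C(=O)O[C@@H]5[C@H]3C4(OCCO4)CC[C@@H]23 | intermediate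
23 | 9α-acetate of 22 | CC(C)(C)[Si](C)(C)OC[C@H]2[C@H](OC(C)=O)[C@@H](OC(=O)[C@H](C)CC)[C@H]5C(=C)C(=O)O[C@@H]5[C@H]3C4(OCCO4)CC[C@@H]23 | intermediate
24 | C4 ketone (ketal removed) | CC(C)(C)[Si](C)(C)OC[C@H]2[C@H](OC(C)=O)[C@@H](OC(=O)[C@H](C)CC)[C@H]5C(=C)C(=O)O[C@@H]5[C@H]3C(=O)CC[C@@H]23 | intermediate
25 | 4(15)-exocyclic alkene, 14-OTBS | CC(C)(C)[Si](C)(C)OC[C@H]2[C@H](OC(C)=O)[C@@H](OC(=O)[C@H](C)CC)[C@H]5C(=C)C(=O)O[C@@H]5[C@H]3C(=C)CC[C@@H]23 | intermediate
26 | 14-alcohol, 4(15)-ene | OC[C@H]2[C@H](OC(C)=O)[C@@H](OC(=O)[C@H](C)CC)[C@H]5C(=C)C(=O)O[C@@H]5[C@H]3C(=C)CC[C@@H]23 | intermediate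
27 | 14-aldehyde, 4(15)-ene | O=C[C@H]2[C@H](OC(C)=O)[C@@H](OC(=O)[C@H](C)CC)[C@H]5C(=C)C(=O)O[C@@H]5[C@H]3C(=C)CC[C@@H]23 | intermediate
28 | 4α,15-epoxy 14-aldehyde | O=C[C@H]2[C@H](OC(C)=O)[C@@H](OC(=O)[C@H](C)CC)[C@H]5C(=C)C(=O)O[C@@H]5[C@H]3[C@@]6(CO6)CC[C@@H]23 | intermediate
29 | CNP0013863.3 | C=C1C(=O)O[C@H]2[C@H]1[C@H](OC(=O)[C@H](C)CC)[C@@H](OC(C)=O)C1=CO[C@@]3(CO)CC[C@@H]1[C@@H]23 | target

**Step count and risks**

Total step count: 16. Longest linear sequence: 16 steps (1 to 29; 7 and 21 are bought).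

Step 4 is the first risk: the carbenoid may also attack the substituted C2=C3 bond of 7 (wrong regioisomer), or the enantioselectivity may be modest. Fallback: starting from 6, the same rhodium-catalysed reaction is run with 3-bromofuran, whose brominated double bond is deactivated and shielded so that only the C4=C5 bond reacts, giving the bromo cycloadduct F1. Negishi coupling of the vinyl bromide with the Reformatsky reagent BrZnCH2CO2Me (Pd2(dba)3, XPhos, THF) then installs the side chain and rejoins the route at 9.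

Step 11 is the second risk: the carboxylate may attack C9 instead of C8, or the acyl group may migrate. Fallback: starting from 20, acid-catalysed hydrolysis (cat. HClO4, THF–H2O, 0 °C), in which the β-disposed lactone carbonyl assists opening at C8, gives the 8β,9α-diol F2. Selective acetylation of the more exposed 9α-hydroxyl (Ac2O, collidine, −20 °C) gives the 9-monoacetate F3, and Steglich esterification of the remaining 8β-hydroxyl with 21 (DCC, DMAP) rejoins the route at 23.

Step 16 is the third risk: the β-acetoxy aldehyde may eliminate acetic acid, or the epoxide may open at C15. Fallback: starting from 27, the epoxidation is run as before to 28, but the ring closure is done in methanol with pyridinium tosylate, so that the hydroxyl of the methyl hemiacetal (a neutral O–H nucleophile) opens the epoxide at C4 and gives the bridged methyl acetal F4. Elimination of methanol (pyridinium tosylate, toluene, 4 Å sieves, 80 °C) then delivers 29.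

**Further compounds**

F1 | step 4 | 7-bromo analogue of 9: 6α,9α-oxygen bridge, C1=C10 and C7=C8, vinyl bromide at C7, C10–CO2Bn, C4 ketal | O=C(OCc1ccccc1)C2=C3CCC4(OCCO4)[C@@H]3[C@H]5O[C@@H]2C=C5Br
F2 | step 11 | 8β,9α-diol (14-OTBS, C4 ketal, methylene lactone) | CC(C)(C)[Si](C)(C)OC[C@H]2[C@H](O)[C@@H](O)[C@H]5C(=C)C(=O)O[C@@H]5[C@H]3C4(OCCO4)CC[C@@H]23
F3 | step 11 | 9α-acetoxy-8β-ol (14-OTBS, C4 ketal, methylene lactone) | CC(C)(C)[Si](C)(C)OC[C@H]2[C@H](OC(C)=O)[C@@H](O)[C@H]5C(=C)C(=O)O[C@@H]5[C@H]3C4(OCCO4)CC[C@@H]23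
F4 | step 16 | bridged C14 methyl acetal of the target skeleton (10αH, C14 anomers, free C15–OH) | C=C1C(=O)O[C@H]2[C@H]1[C@H](OC(=O)[C@H](C)CC)[C@@H](OC(C)=O)[C@@H]1C(OC)O[C@@]3(CO)CC[C@@H]1[C@@H]23
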